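The data were generated by integration with constants of no real substance, noise included.

At the first reading of Thursday's run, 0.333 min in, target already stands at 13.5% of the charge, and neither run moves much up to 4.00 min. So I replace each curve by its mean, the end fraction: 19.1% of the charge for Tuesday's run, 13.4% for Thursday's.

| setting | Tuesday's | Thursday's | summer | dusk | midnight |
|---|---|---|---|---|---|
| starting material | 0.44 M | 1.9 M | 0.30 M | 0.60 M | 1.2 M |
| gas phase | 200 mM (held) | 200 mM (held) | 200 mM (held) | 200 mM (held) | 200 mM (held) |
| remark | run made earlier | run made earlier |  |  |  |
| time |  |  | 4.0 min | 4.0 min | 4.0 min |

| run | time / min | target / % |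
|---|---|---|
| Tuesday's | 0.500 | 19.0 |
| Tuesday's | 1.00 | 18.8 |
| Tuesday's | 1.50 | 19.0 |
| Tuesday's | 2.50 | 19.4 |
| Tuesday's | 3.00 | 19.4 |
| Tuesday's | 4.00 | 19.1 |
| Thursday's | 0.333 | 13.5 |
| Thursday's | 0.500 | 13.9 |
| Thursday's | 0.667 | 13.6 |
| Thursday's | 1.00 | 13.2 |
| Thursday's | 1.50 | 13.0 |
| Thursday's | 2.50 | 13.2 |
| Thursday's | 4.00 | 13.3 |

(readings scatter by 0.3 percentage points)

- at the start none of the gas is dissolved
- reactions considered so far: target <-> isomer of the product; 2 dissolved gas -> self-condensation product; starting material -> side product; gas phase <-> dissolved gas; starting material + dissolved gas -> target; starting material -> decomposition product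
- "hardly changes" means that all values lie within two and a half points (for a concentration: within two and a half percent of the largest)

- amount of target at the end, in percent of the starting material charged for summer, dusk, midnight, in this order
- how the row runs (falls all the way / falls, then rises / rises all the way / rises, then falls / hardly changes)

Those means carry standard errors of 0.12 percentage points and 0.11 points. But Thursday's readings from 1.00 min on average 13.2%, lower than the mean by 0.21 points, so I trust my figure for midnight no closer than that.

I take two ways to the row. The first is a ruler: a straight line in the end fraction through both means. The second starts from the gas. Suppose dissolved gas is fed in proportion to its shortfall from saturation and eaten in proportion to starting material, whose curve I again replace by a mean that scales with the charge. The mean gas level then falls as a hyperbola in the charge. If the end fraction follows that level, its reciprocal is a straight line in the charge. Through the two means this gives a lean fraction of 21.9% and a thinning charge of 2.97 M, the intercept of that reciprocal line divided by its slope.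

| flask | charge | ruler | reciprocal line |
|---|---|---|---|
| summer | 0.30 M | 19.7% | 19.9% |
| dusk | 0.60 M | 18.5% | 18.3% |
| midnight | 1.2 M | 16.1% | 15.6% |

Both ways share their two means, so their closeness for summer and dusk is no check. For midnight they part by 0.5 points, more than the doubt above, so one of them cheats. The ruler has no gas balance behind it, so I commit to the reciprocal line, which falls all the way.

The forecast says 20%, 18%, 15.5% and falls all the way, on the ground that “Richer charges draw the dissolved gas down”. The flasks give 19.9%, 18.2%, 15.6%: falls all the way.

    target ⇌ isomer of the product (K = 0.140, k = 0.00850 s⁻¹)
    2 dissolved gas → self-condensation product (k = 0.0790 M⁻¹ s⁻¹)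
    starting material → side product (k = 0.140 s⁻¹)
    gas phase ⇌ dissolved gas, rate k4*(csat - [dissolved gas]) (kL = 0.170 s⁻¹)
    starting material + dissolved gas → target (k = 0.530 M⁻¹ s⁻¹)
    starting material → decomposition product (k = 1.30 × 10⁻⁵ s⁻¹)

Starting from summer's result, the thinning charge of 2.97 M carries to 18.2% for dusk and 15.6% for midnight. In summer, the path to side product has 99.4% of its turnover behind it at 0.400 min, and starting material, the limiting reagent, stands at 0% of its charge at 2.00 min. In the same flask, uptake of gas has 57% of its turnover behind it at 2.00 min and is still making dissolved gas 1.00 times as fast as it is used at 4.00 min, when side product stands at 77.3% of summer's charge and 82.2% of midnight's.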